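If you put concentration on a logarithmic axis, this flask stands midway between the delta and beta runs, since 20.0 mM is the geometric mean of 10 mM and 40 mM.

| flask | L | Z | Q | remark | time |
|---|---|---|---|---|---|
| delta | 10 mM | 0.80 equiv | 1.1 equiv | run made earlier |  |
| beta | 40 mM | 0.80 equiv | 1.1 equiv | run made earlier |  |
| zeta | 20 mM | 0.80 equiv | 0.55 equiv | run made earlier |  |
| flask | 20 mM | 0.800 equiv | 1.10 equiv |  | 25 min |

- delta (time / min: D / %): 0.200: 1; 0.417: 4; 0.833: 7; 1.50: 8; 4.00: 4; 8.00: 0; 15.0: 0
- beta (time / min: D / %): 0.200: 12; 0.417: 16; 0.833: 14; 1.50: 7; 4.00: 1; 8.00: 0; 15.0: 3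
- zeta (time / min: D / %): 0.200: 3; 0.667: 5; 1.50: 4; 5.00: 1; 15.0: 0

(readings scatter by 1.5 percentage points)

- the best time, 25 min at the latest, for D
- the amount of D, in percent of the L charged, at that time
- the first time at which D reaches 8.3 %, in the same percent, in min

- the analysis behind the earlier runs scatters by 1.5 percentage points, standard deviation

So work in logarithms and take the midpoint of the peak heights and peak times of these two runs, whose equivalents of Z and Q are the same. Their peak readings are 8 % at 1.50 min for delta and 16 % at 0.417 min for beta, so I place the peak of the flask at 11.3 % and 0.791 min.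

Now climb the ladder of times, fastest rung first. The lowest rung is the rise. Beta reads 12 % at 0.200 min, a fraction 0.750 of its peak reading, and the level asked is a fraction 0.734 of my peak. Stretching beta's clock by 1.90 puts that level at 0.379 min. The next rung is the peak itself. The top rung is the fall: delta reads 0 % at 8.00 min and zeta 0 % at 15.0 min, and I take beta's late 3 % at 15.0 min for scatter, so I expect no later maximum in this flask before 25 min.

Zeta also shows what Q does. With 0.55 equiv of Q against 1.10 equiv at the same 20 mM, it peaks at a reading of 5 %. That gives 1.18 for the Q slope, the logarithm of the ratio of peak heights over the logarithm of the ratio of Q charges. It is itself a reading, carrying the scatter of 1.5 percentage points.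

The forecast, made from the same runs, puts D at 11 % at 0.7 min, earlier than my time, and the level at 0.37 min, reasoning that “peak height roughly as the square root of concentration”.

The flask gives 11.9 % at 0.781 min and reaches the level at 0.405 min.

    L + Q → E (k = 2.60 /M/s)
    Q + Z → X (k = 1.60 /M/s)
    E + X → D (k = 5.90 /M/s)
    D → G (k = 0.0390 /s)
    L ⇌ J (K = 0.800, k = 0.0710 /s)

Q, the limiting reagent of this flask, is down to 1.64 % of its own charge at 2.50 min. Carry the Q slope from the height of the flask to a neighbour flask, the same but for 0.660 equiv of Q, and you get 6.52 %; that neighbour flask gives 6.60 %.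

(Readings and results come from a simulation with constants of no real substance, noise included.)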